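**Retrosynthetic overview**

- The strategy rests on the ring arc C1(=O)–C6H(OH)–C5H2–C4H2–C3(OH), which is the uncut five-carbon chain of (R)-2-hydroxyglutaric acid, while ring C2 and the exocyclic acyl C=O are the CH3–C(=O) end of a C19 methyl ketone.
- Key disconnection: both ring bonds at C2 (C2–C3 and C2–C1) are cut, giving (8E,10E)-nonadeca-8,10-dien-2-one and an O-silylated dimethyl (R)-2-hydroxyglutarate. In the forward sense this is a crossed Claisen followed by a Dieckmann-type closure on the same carbon.
- The dienone is cut at the central sigma bond of the diene (Suzuki–Miyaura) into an (E)-iodoalkenyl methyl ketone (from 6-chlorohex-1-yne by hydrozirconation–iodination and acetoacetate chain extension) and an (E)-decenylboronate (from dec-1-yne).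
- Ring order: the only ring, the six-membered carbocycle, is closed in the penultimate step. The stereocentre is bought with (R)-5-oxotetrahydrofuran-2-carboxylic acid, and no oxidant is used once the diene exists.

Key step: step 8

Assumption: the 2-acylcyclohexane-1,3-dione is written throughout as the enol tautomer of the target SMILES (3-hydroxy-2-acylcyclohex-2-en-1-one with the carbinol at C6); the enol tautomers interconvert rapidly and are treated as one compound.

**Route**

Step 1
Reactants: 1 6-chlorohex-1-yne
Product: 3 (E)-6-chloro-1-iodohex-1-ene, via alkenylzirconocene chloride 2 (not isolated)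
Conditions: Cp2Zr(H)Cl (1.2 equiv), THF, rt; then I2 (1.2 equiv), 0 °C
Reagents that add atoms: iodine, II
Why: Hydrozirconation adds Zr–H syn across the terminal alkyne with zirconium at the terminal carbon, and iodinolysis of the C–Zr bond proceeds with retention, so the E-iodoalkene should result while the primary alkyl chloride is inert to both reagents (hydrozirconation–iodination).

Step 2
Reactants: 3 (E)-6-chloro-1-iodohex-1-ene; 4 tert-butyl acetoacetate (2 equiv)
Product: 6 tert-butyl (7E)-2-acetyl-8-iodooct-7-enoate (racemic at C2), via (E)-1,6-diiodohex-1-ene 5 (not isolated)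
Conditions: K2CO3 (2 equiv), NaI (0.2 equiv), DMF, 65 °C
Reagents that add atoms: none
Why: In this acetoacetic ester alkylation the catalytic iodide turns the primary chloride into the more reactive iodide 5 in the flask (Finkelstein exchange), which the stabilised potassium enolate of 4 displaces in an SN2 reaction, the excess of 4 holding back dialkylation and the alkenyl iodide being inert to substitution.

Step 3
Reactants: 6 tert-butyl (7E)-2-acetyl-8-iodooct-7-enoate
Product: 8 (E)-9-iodonon-8-en-2-one, via beta-keto acid 7 (not isolated)
Conditions: TFA, CH2Cl2, rt; concentrate; toluene, 90 °C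
Reagents that add atoms: none
Why: Acidolysis of the tert-butyl ester (loss of 2-methylpropene) frees the beta-keto acid 7, which decarboxylates through the usual six-membered transition state on warming (ketonic cleavage of the acetoacetic ester synthesis), conditions that should leave the alkenyl iodide untouched.

Step 4
Reactants: 9 dec-1-yne
Product: 10 2-[(E)-dec-1-en-1-yl]-4,4,5,5-tetramethyl-1,3,2-dioxaborolane
Conditions: pinacolborane (1.1 equiv), Cp2Zr(H)Cl (5 mol %), Et3N (10 mol %), neat, 60 °C
Reagents that add atoms: pinacolborane, [H]B1OC(C)(C)C(C)(C)O1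
Why: Zirconium-catalysed hydroboration of a terminal alkyne with pinacolborane is a syn, anti-Markovnikov addition and should therefore deliver the E-alkenylboronate as a single regio- and stereoisomer.

Step 5
Reactants: 8 (E)-9-iodonon-8-en-2-one; 10 2-[(E)-dec-1-en-1-yl]-4,4,5,5-tetramethyl-1,3,2-dioxaborolane
Product: 11 (8E,10E)-nonadeca-8,10-dien-2-one
Conditions: Pd(PPh3)4 (5 mol %), 2 M aq. K3PO4 (3 equiv), THF, 50 °C, degassed
Reagents that add atoms: none
Why: The Suzuki–Miyaura sp2–sp2 coupling proceeds with retention of configuration at both alkenyl partners, so the E,E-diene should form at its central sigma bond, and the mild aqueous phosphate base spares the enolisable methyl ketone.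

Step 6
Reactants: 12 (R)-5-oxotetrahydrofuran-2-carboxylic acid
Product: 13 dimethyl (R)-2-hydroxypentanedioate
Conditions: HCl (cat.) in anhydrous MeOH, rt; solid NaHCO3, filter, concentrate below 25 °C; use at once
Reagents that add atoms: methanol, CO
Why: Acid-catalysed methanolysis of the lactone together with Fischer esterification of the acid in a large excess of methanol should give the open hydroxy diester by acyl–oxygen cleavage only, so the C2–O bond and the R configuration are untouched, and the acid is neutralised before cold concentration so that the product does not close back to the lactone.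

Step 7
Reactants: 13 dimethyl (R)-2-hydroxypentanedioate
Product: 14 dimethyl (R)-2-[(tert-butyldimethylsilyl)oxy]pentanedioate
Conditions: TBSCl (1.3 equiv), imidazole (2.5 equiv), DMF, 0 °C to rt
Reagents that add atoms: tert-butyldimethylsilyl chloride, CC(C)(C)[Si](C)(C)Cl
Why: Imidazole-promoted silylation of the secondary alcohol caps the only nucleophile able to relactonise and gives a base-stable ether for the Claisen chemistry, without touching the stereocentre.

Step 8
Reactants: 11 (8E,10E)-nonadeca-8,10-dien-2-one; 14 dimethyl (R)-2-[(tert-butyldimethylsilyl)oxy]pentanedioate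
Product: 18 (R)-6-[(tert-butyldimethylsilyl)oxy]-3-hydroxy-2-[(7E,9E)-octadeca-7,9-dienoyl]cyclohex-2-en-1-one, via lithium enolate 15 (not isolated), via diketo ester 16 (not isolated), via regioisomeric diketo ester 17 (not isolated)
Conditions: LiN(SiMe3)2 (1.05 equiv), THF, −78 °C; 14 (1.1 equiv); LiN(SiMe3)2 (1.2 equiv) added slowly, −78 to 0 °C; KOt-Bu (1.5 equiv), 0 °C to rt; 1 M HCl to pH 3–4, 0 °C
Reagents that add atoms: none
Why: Proposed new method: deprotonation of 11 by the hindered amide at −78 °C should give the methyl-side lithium enolate 15, which adds to an ester carbonyl of 14 and expels methoxide (crossed Claisen) to give the diketo ester 16 (attack at the unhindered C5 ester) and possibly its regioisomer 17 (attack at the C1 ester), each deprotonated at once to its diketonate by the second portion of base; after exchange to the potassium salt and warming, the central diketonate carbon acylates the remaining ester and the strongly acidic triketone is withdrawn as its triketonate, which only the final acidification protonates. The closest known reaction types are the crossed Claisen condensation of ketone lithium enolates with esters and the alkoxide-mediated Dieckmann-type cyclisation of 5,7-dioxoalkanoates to 2-acylcyclohexane-1,3-diones; what is new is running both on one carbon in one flask with a chiral 2-silyloxyglutarate. The six-membered carbocycle closes by a 6-exo-trig attack of the diketonate carbon on the ester carbonyl, and since the two ester carbons are 1,5-related and both end up bonded to the former methyl carbon, 16 and 17 give the same ring. No stereocentre is created, and C6 keeps the R configuration of 14 because none of its bonds is broken. The step needs enolisation at CH3 rather than C3 of the ketone (secured by the bulky base at low temperature and by the fact that only methyl-side acylation leads on to the stable triketonate), C- rather than O-acylation (any enol lactone is reopened by methoxide and drains to the same triketonate) and no epimerisation at the carbinol carbon (its hydrogen is alpha only to an ester in 14 and 16, or to a carbonyl already belonging to an anionic diketonate or triketonate in 17 and 18, so it is the least acidic activated C–H present).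

Step 9
Reactants: 18 (R)-6-[(tert-butyldimethylsilyl)oxy]-3-hydroxy-2-[(7E,9E)-octadeca-7,9-dienoyl]cyclohex-2-en-1-one
Product: 19 (R)-3,6-dihydroxy-2-[(7E,9E)-octadeca-7,9-dienoyl]cyclohex-2-en-1-one (target CNP0169831.1)
Conditions: HF·pyridine, pyridine, THF, 0 °C to rt (plastic vessel)
Reagents that add atoms: none
Why: Fluoride-driven cleavage of the Si–O bond under buffered acidic conditions (silyl ether deprotection) should free the C6 carbinol while avoiding the basic or oxidising media that would threaten the alpha-ketol stereocentre, the triketone and the diene.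

**Compound list**

1 | 6-chlorohex-1-yne | C#CCCCCCl | starting material
2 | (E)-(6-chlorohex-1-en-1-yl)zirconocene chloride, Cp2Zr(Cl)CH=CH(CH2)4Cl | ClCCCC/C=C/[Zr](Cl)(C1C=CC=C1)C1C=CC=C1 | intermediate
3 | (E)-6-chloro-1-iodohex-1-ene | ClCCCC/C=C/I | intermediate
4 | tert-butyl acetoacetate | CC(=O)CC(=O)OC(C)(C)C | starting material
5 | (E)-1,6-diiodohex-1-ene | ICCCC/C=C/I | intermediate
6 | tert-butyl (7E)-2-acetyl-8-iodooct-7-enoate (racemic at C2) | CC(=O)C(CCCC/C=C/I)C(=O)OC(C)(C)C | intermediate
7 | (7E)-2-acetyl-8-iodooct-7-enoic acid | CC(=O)C(CCCC/C=C/I)C(=O)O | intermediate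
8 | (E)-9-iodonon-8-en-2-one | CC(=O)CCCCC/C=C/I | intermediate
9 | dec-1-yne | CCCCCCCCC#C | starting material
10 | 2-[(E)-dec-1-en-1-yl]-4,4,5,5-tetramethyl-1,3,2-dioxaborolane | CCCCCCCC/C=C/B1OC(C)(C)C(C)(C)O1 | intermediate
11 | (8E,10E)-nonadeca-8,10-dien-2-one | CC(=O)CCCCC/C=C/C=C/CCCCCCCC | intermediate
12 | (R)-5-oxotetrahydrofuran-2-carboxylic acid | O=C1CC[C@H](C(=O)O)O1 | starting material
13 | dimethyl (R)-2-hydroxypentanedioate | COC(=O)CC[C@@H](O)C(=O)OC | intermediate
14 | dimethyl (R)-2-[(tert-butyldimethylsilyl)oxy]pentanedioate | COC(=O)CC[C@@H](O[Si](C)(C)C(C)(C)C)C(=O)OC | intermediate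
15 | lithium (8E,10E)-nonadeca-1,8,10-trien-2-olate | [Li+].[O-]C(=C)CCCCC/C=C/C=C/CCCCCCCC | intermediate
16 | methyl (2R,13E,15E)-2-[(tert-butyldimethylsilyl)oxy]-5,7-dioxotetracosa-13,15-dienoate (present as its diketonate) | CCCCCCCC/C=C/C=C/CCCCCC(=O)CC(=O)CC[C@@H](O[Si](C)(C)C(C)(C)C)C(=O)OC | intermediate
17 | methyl (4R,13E,15E)-4-[(tert-butyldimethylsilyl)oxy]-5,7-dioxotetracosa-13,15-dienoate (present as its diketonate) | CCCCCCCC/C=C/C=C/CCCCCC(=O)CC(=O)[C@H](O[Si](C)(C)C(C)(C)C)CCC(=O)OC | intermediate
18 | (R)-6-[(tert-butyldimethylsilyl)oxy]-3-hydroxy-2-[(7E,9E)-octadeca-7,9-dienoyl]cyclohex-2-en-1-one | CCCCCCCC/C=C/C=C/CCCCCC(=O)C1=C(O)CC[C@@H](O[Si](C)(C)C(C)(C)C)C1=O | intermediate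
19 | (R)-3,6-dihydroxy-2-[(7E,9E)-octadeca-7,9-dienoyl]cyclohex-2-en-1-one | CCCCCCCC/C=C/C=C/CCCCCC(=O)C1=C(O)CC[C@@H](O)C1=O | target

**Totals**

Total step count: 9.
Longest linear sequence: 6 steps (steps 1, 2, 3, 5, 8, 9).

**Steps most likely to fail**

1. Step 8 (Proposed new method).
 - What may go wrong: quenching of the enolate by proton transfer from the first-formed diketone; over-acylation of the diester by a second enolate; sluggish ring closure of the chelated diketonate; partial loss of configuration by reversible deprotonation alpha to the ester while the alkoxide is present.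
 - Fallback: it separates the two C–C bond formations and uses only known reaction types, setting out from 14 and the enolate 15 of ketone 11. Saponification of 14 (LiOH, THF/H2O, 0 °C, careful acidification) should give (R)-2-[(tert-butyldimethylsilyl)oxy]pentanedioic acid F1. Dehydration with DCC in CH2Cl2 at 0 °C then gives the cyclic anhydride (3R)-3-[(tert-butyldimethylsilyl)oxy]oxane-2,6-dione F2. The anhydride is opened at −78 °C by two equivalents of 15 (the second acting as base, ketone 11 being recovered), a known acylation of ketone enolates by cyclic anhydrides. This should give (2R,13E,15E)-2-[(tert-butyldimethylsilyl)oxy]-5,7-dioxotetracosa-13,15-dienoic acid F3, possibly with its regioisomer (4R,13E,15E)-4-[(tert-butyldimethylsilyl)oxy]-5,7-dioxotetracosa-13,15-dienoic acid F4. Esterification with Me3SiCHN2 in MeOH/toluene at 0 °C converts these into 16 and 17, now isolated. NaOMe in MeOH (rt to 40 °C), the known cyclisation of 5,7-dioxoalkanoates, closes both to the same ring, and the fallback rejoins the route at 18.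

2. Step 9.
 - What may go wrong: slow cleavage of the hindered silyl ether beside the chelating triketone, or degradation of the acid-sensitive product on prolonged exposure to HF.
 - Fallback: it changes the protecting-group strategy to a solvolytically labile ether and sets out from 13. Et3SiCl and imidazole in DMF should give dimethyl (R)-2-[(triethylsilyl)oxy]pentanedioate F5. This is taken with 11 through the conditions of step 8, by way of the unisolated methyl (2R,13E,15E)-5,7-dioxo-2-[(triethylsilyl)oxy]tetracosa-13,15-dienoate F6 and methyl (4R,13E,15E)-5,7-dioxo-4-[(triethylsilyl)oxy]tetracosa-13,15-dienoate F7. The product is (R)-3-hydroxy-2-[(7E,9E)-octadeca-7,9-dienoyl]-6-[(triethylsilyl)oxy]cyclohex-2-en-1-one F8. Solvolysis in AcOH/THF/H2O at rt then frees the carbinol without fluoride, and the fallback rejoins the route at 19.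

3. Step 6.
 - What may go wrong: re-closure of the hydroxy diester to the lactone ester during the acid-catalysed equilibration or on concentration, leaving material that cannot be silylated.
 - Fallback: it avoids acid altogether and sets out from 12. KOH (2 equiv) in aqueous MeOH opens the lactone to dipotassium (R)-2-hydroxypentanedioate F9. After drying, MeI in DMF at rt alkylates both carboxylates under neutral conditions, and the fallback rejoins the route at 13, which is silylated at once as in step 7.

**Further compounds**

F1 | step 8 | (R)-2-[(tert-butyldimethylsilyl)oxy]pentanedioic acid | OC(=O)CC[C@@H](O[Si](C)(C)C(C)(C)C)C(=O)O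
F2 | step 8 | (3R)-3-[(tert-butyldimethylsilyl)oxy]oxane-2,6-dione | O=C1CC[C@@H](O[Si](C)(C)C(C)(C)C)C(=O)O1
F3 | step 8 | (2R,13E,15E)-2-[(tert-butyldimethylsilyl)oxy]-5,7-dioxotetracosa-13,15-dienoic acid | CCCCCCCC/C=C/C=C/CCCCCC(=O)CC(=O)CC[C@@H](O[Si](C)(C)C(C)(C)C)C(=O)O
F4 | step 8 | (4R,13E,15E)-4-[(tert-butyldimethylsilyl)oxy]-5,7-dioxotetracosa-13,15-dienoic acid | CCCCCCCC/C=C/C=C/CCCCCC(=O)CC(=O)[C@H](O[Si](C)(C)C(C)(C)C)CCC(=O)O
F5 | step 9 | dimethyl (R)-2-[(triethylsilyl)oxy]pentanedioate | COC(=O)CC[C@@H](O[Si](CC)(CC)CC)C(=O)OC
F6 | step 9 | methyl (2R,13E,15E)-5,7-dioxo-2-[(triethylsilyl)oxy]tetracosa-13,15-dienoate | CCCCCCCC/C=C/C=C/CCCCCC(=O)CC(=O)CC[C@@H](O[Si](CC)(CC)CC)C(=O)OC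
F7 | step 9 | methyl (4R,13E,15E)-5,7-dioxo-4-[(triethylsilyl)oxy]tetracosa-13,15-dienoate | CCCCCCCC/C=C/C=C/CCCCCC(=O)CC(=O)[C@H](O[Si](CC)(CC)CC)CCC(=O)OC
F8 | step 9 | (R)-3-hydroxy-2-[(7E,9E)-octadeca-7,9-dienoyl]-6-[(triethylsilyl)oxy]cyclohex-2-en-1-one | CCCCCCCC/C=C/C=C/CCCCCC(=O)C1=C(O)CC[C@@H](O[Si](CC)(CC)CC)C1=O
F9 | step 6 | dipotassium (R)-2-hydroxypentanedioate | [K+].[K+].[O-]C(=O)CC[C@@H](O)C([O-])=O
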